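Ring A (cyclohexene: labdane C12–C15 plus caryophyllane C4′ and C5′; labdane locants plain, caryophyllane primed) shares its C4′–C5′ bond with nine-membered ring B, and C4′ carries a carboxyl 1,4 to C14. A 2-pyrone is therefore the four-carbon partner: its carbonyl is the future C12′ acid, and a terminal alkene (C5′=C15) tethered at pyrone C3 adds across C3/C6. This intramolecular Diels–Alder reaction forms C14–C15 and C4′–C5′, closing rings A and B together from a seco-caryophyllene chain made by cutting (−)-β-caryophyllene at C4′=C5′. The lactone bridge then directs hydride in SN2′ fashion to C12, moving the alkene to C13=C14 and freeing the acid.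

Key step: step 10

Remark (assumption and notation): (−)-β-caryophyllene and trans-communic acid are taken as commercial natural products; positions in intermediates carry the locant of the target atom they become; fragment A = (1R,4S)-4-(hexa-1,5-dien-2-yl)-2,2-dimethylcyclobutyl; fragment B = (1S,4aR,5S,8aR)-5-carboxy-5,8a-dimethyl-2-methylidenedecahydronaphthalen-1-yl (the decalin of trans-communic acid, attached through labdane C9); the C19 acid is carried unprotected.

Step 1
Reactants: 1 (−)-β-caryophyllene
Product: 2 4-[(1S,2R)-3,3-dimethyl-2-(3-oxobutyl)cyclobutyl]pent-4-enal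
Conditions: O3 (1.0 equiv), CH2Cl2/MeOH, −78 °C; then Me2S, −78 °C → rt
Reagents that add atoms: ozone, [O-][O+]=O
Why: Chemoselective ozonolysis with reductive work-up, the strained trisubstituted C4′=C5′ alkene reacting far faster than the exocyclic C8′=C13′ methylene; the cyclobutane centres are untouched.

Step 2
Reactants: 2 keto aldehyde
Product: 3 4-(fragment A)butan-2-one
Conditions: Ph3PCH3Br, KN(SiMe3)2, THF, 0 °C; then 2 (1.05 equiv ylide), −78 °C → 0 °C
Reagents that add atoms: methyltriphenylphosphonium bromide, C[P+](c1ccccc1)(c1ccccc1)c1ccccc1.[Br-]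
Why: Wittig methylenation, in which the non-stabilised ylide should take the aldehyde well before the methyl ketone at low temperature, installing C15.

Step 3
Reactants: 3 methyl ketone
Product: 5 1-diazo-4-(fragment A)butan-2-one, via trifluoroacetyl diketone 4 (not isolated)
Conditions: LiN(SiMe3)2, THF, −78 °C; CF3CO2CH2CF3; then MsN3, Et3N, H2O, MeCN, rt
Reagents that add atoms: methanesulfonyl azide, CS(=O)(=O)N=[N+]=[N-]
Why: Danheiser detrifluoroacetylative diazo transfer, the kinetic enolate forming at the methyl group so that the diazo group ends on the terminal carbon.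

Step 4
Reactants: 5 diazo ketone
Product: 7 methyl 4-(fragment A)butanoate, via ketene 6 (not isolated)
Conditions: PhCO2Ag (10 mol%), Et3N, MeOH, rt, dark
Reagents that add atoms: methanol, CO
Why: Silver-catalysed Wolff rearrangement, the 1,2-shift of C3′ giving a ketene that methanol traps, so that the old methyl carbon becomes the nucleophilic α-CH2 (future C4′) and the old ketone carbon the ester (future C12′).

Step 5
Reactants: 8 trans-communic acid
Product: 9 2-(fragment B)acetaldehyde (12-oxo-13,14,15,16-tetranorlabd-8(17)-en-19-oic acid)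
Conditions: O3 (1.0 equiv, Sudan Red 7B end point), CH2Cl2/MeOH, −78 °C; then Me2S
Reagents that add atoms: ozone, [O-][O+]=O
Why: Chemoselective ozonolysis, the electron-rich trisubstituted C12=C13 bond of the diene being expected to react before the hindered exocyclic C8=C17 alkene, which leaves C12 as the aldehyde and the decalin centres untouched.

Step 6
Reactants: 7 methyl ester; 9 aldehyde acid
Product: 10 methyl 2-[2-(fragment A)ethyl]-3-hydroxy-4-(fragment B)butanoate (mixture at C4′ and C12)
Conditions: 7, LiN(iPr)2, THF, −78 °C; then 9 (pre-treated with LiN(SiMe3)2, 1.0 equiv, THF, −78 °C); aq. NH4Cl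
Reagents that add atoms: none
Why: Aldol addition of the lithium ester enolate to the aldehyde, with the hindered C19 acid held as its lithium carboxylate; both new centres become sp2 later, so their configuration is irrelevant.

Step 7
Reactants: 10 β-hydroxy ester
Product: 11 methyl 2-[2-(fragment A)ethyl]-3-oxo-4-(fragment B)butanoate
Conditions: Dess–Martin periodinane, CH2Cl2, 0 °C → rt
Reagents that add atoms: none
Why: Dess–Martin oxidation of the secondary alcohol to the β-keto ester under near-neutral conditions that spare the four alkenes.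

Step 8
Reactants: 11 β-keto ester
Product: 12 methyl (2Z)-2-[2-(fragment A)ethyl]-4-(fragment B)-3-(trifluoromethylsulfonyloxy)but-2-enoate
Conditions: NaH (2.2 equiv), THF, 0 °C; then PhNTf2, 0 °C → rt
Reagents that add atoms: N-phenylbis(trifluoromethanesulfonimide), O=S(=O)(N(c1ccccc1)S(=O)(=O)C(F)(F)F)C(F)(F)F
Why: O-Triflation of the sodium-chelated β-keto ester enolate, which should place the triflate cis to the ester (Z), the geometry that later allows lactonisation.

Step 9
Reactants: 12 enol triflate
Product: 14 3-[2-(fragment A)ethyl]-4-[(fragment B)methyl]-5-methyl-2H-pyran-2-one, via ethoxydienoate 13 (not isolated)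
Conditions: EtOC≡CMe, HBpin, Cp2Zr(H)Cl (5 mol%), CH2Cl2, rt; then 12, Pd(dppf)Cl2 (5 mol%), K3PO4, THF/H2O, 50 °C; then TsOH·H2O (20 mol%), acetone/H2O, 40 °C
Reagents that add atoms: 1-ethoxyprop-1-yne, CCOC#CC; water, O
Why: Hydroboration of the ynol ether puts boron on the methyl-bearing carbon, Suzuki–Miyaura coupling with the vinylogous acyl triflate proceeds with retention, and acid hydrolysis of the enol ether to the C14 aldehyde followed by enol lactonisation onto the cis ester closes the 2-pyrone.

Step 10
Reactants: 14 pyrone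
Product: 15 bridged lactone (2-oxabicyclo[2.2.2]oct-5-en-3-one: C12′(=O)–O bridges C4′ and C14, alkene C12=C13, ethano bridge C5′–C15; ring B closed through C4′–C5′; C6′ on C5′ syn to the lactone bridge)
Conditions: 15 kbar, CH2Cl2 (0.005 M), BHT (cat.), 60 °C
Reagents that add atoms: none
Why: Concerted suprafacial [4+2] cycloaddition with the 2-pyrone as diene (termini C4′ and C14) and the tethered monosubstituted alkene C5′=C15 as dienophile; the closest known type is the intramolecular pyrone–alkene Diels–Alder reaction that gives 2-oxabicyclo[2.2.2]octenones, here run under pressure at moderate temperature so that the CO2 bridge is kept. Ring A closes as the cycloadduct ring, the nine-membered ring B closes as the tether ring in the fused mode through the C4′–C5′ bond, and the lactone bridge C12′(=O)–O–C14 is a temporary third ring. C4′ and C5′ are set together: with C6′ on the lactone side of the dienophile the A/B fusion is trans (C3′ and C6′ anti across the forming bond, as in the E-alkene of caryophyllene), and the trans-cyclobutane (C1′, C9′) should relay the facial sense through the ring-B conformation, the required one placing ring A on the face that caryophyllene offers to external reagents in its epoxidation; C14 is fixed by the cage and erased in step 11. The step needs chemoselectivity for C5′=C15 over the two 1,1-disubstituted alkenes: C8′=C13′ would have to join two fully substituted carbons and build a trans-bicyclo[4.2.0]octane, and C8=C17 cannot span the diene termini. It needs the fused and not the bridged regiochemistry, which the tether (smaller ring) and the usual preference of a monosubstituted alkene to bond through its CH2 terminus to the oxygen-bearing pyrone C6 both favour. High dilution suppresses dimerisation, and the medium-ring closure with an unactivated alkene is the main risk.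

Step 11
Reactants: 15 bridged lactone
Product: 16 target CNP0330729.1 (ring A cyclohex-13-ene; 12′,19-dioic acid; C12′ carboxyl, C6′ and C11 on the same face of ring A)
Conditions: Pd(OAc)2 (10 mol%), n-Bu3P (40 mol%), HCO2H, Et3N, THF, 60 °C
Reagents that add atoms: none
Why: Tsuji-type formate hydrogenolysis in which zerovalent palladium ionises the allylic C14–O bond with inversion and delivers hydride to the more substituted allyl terminus C12 on the face opposite the departing carboxylate, so H-12 ends trans to the C12′ acid, the alkene moves to C13=C14 and the acid is released.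

Compound list
1 | (−)-β-caryophyllene, (1R,4E,9S)-4,11,11-trimethyl-8-methylidenebicyclo[7.2.0]undec-4-ene | C/C1=C\CCC(=C)[C@H]2CC(C)(C)[C@@H]2CC1 | starting material
2 | 4-[(1S,2R)-3,3-dimethyl-2-(3-oxobutyl)cyclobutyl]pent-4-enal | O=CCCC(=C)[C@H]1CC(C)(C)[C@@H]1CCC(C)=O | intermediate
3 | 4-(fragment A)butan-2-one | C=CCCC(=C)[C@H]1CC(C)(C)[C@@H]1CCC(C)=O | intermediate
4 | 1,1,1-trifluoro-6-(fragment A)hexane-2,4-dione | C=CCCC(=C)[C@H]1CC(C)(C)[C@@H]1CCC(=O)CC(=O)C(F)(F)F | intermediate
5 | 1-diazo-4-(fragment A)butan-2-one | C=CCCC(=C)[C@H]1CC(C)(C)[C@@H]1CCC(=O)C=[N+]=[N-] | intermediate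
6 | 4-(fragment A)but-1-en-1-one (ketene) | C=CCCC(=C)[C@H]1CC(C)(C)[C@@H]1CCC=C=O | intermediate
7 | methyl 4-(fragment A)butanoate | C=CCCC(=C)[C@H]1CC(C)(C)[C@@H]1CCCC(=O)OC | intermediate
8 | trans-communic acid, labda-8(17),12E,14-trien-19-oic acid | C=C/C(C)=C/C[C@H]1C(=C)CC[C@@H]2[C@]1(C)CCC[C@]2(C)C(=O)O | starting material
9 | 2-(fragment B)acetaldehyde | O=CC[C@H]1C(=C)CC[C@@H]2[C@]1(C)CCC[C@]2(C)C(=O)O | intermediate
10 | methyl 2-[2-(fragment A)ethyl]-3-hydroxy-4-(fragment B)butanoate | C=CCCC(=C)[C@H]1CC(C)(C)[C@@H]1CCC(C(=O)OC)C(O)C[C@H]1C(=C)CC[C@@H]2[C@]1(C)CCC[C@]2(C)C(=O)O | intermediate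
11 | methyl 2-[2-(fragment A)ethyl]-3-oxo-4-(fragment B)butanoate | C=CCCC(=C)[C@H]1CC(C)(C)[C@@H]1CCC(C(=O)OC)C(=O)C[C@H]1C(=C)CC[C@@H]2[C@]1(C)CCC[C@]2(C)C(=O)O | intermediate
12 | methyl (2Z)-2-[2-(fragment A)ethyl]-4-(fragment B)-3-(trifluoromethylsulfonyloxy)but-2-enoate | C=CCCC(=C)[C@H]1CC(C)(C)[C@@H]1CC/C(C(=O)OC)=C(/OS(=O)(=O)C(F)(F)F)C[C@H]1C(=C)CC[C@@H]2[C@]1(C)CCC[C@]2(C)C(=O)O | intermediate
13 | methyl (2Z,4E)-5-ethoxy-2-[2-(fragment A)ethyl]-3-[(fragment B)methyl]-4-methylpenta-2,4-dienoate | C=CCCC(=C)[C@H]1CC(C)(C)[C@@H]1CC/C(C(=O)OC)=C(/C(C)=C/OCC)C[C@H]1C(=C)CC[C@@H]2[C@]1(C)CCC[C@]2(C)C(=O)O | intermediate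
14 | 3-[2-(fragment A)ethyl]-4-[(fragment B)methyl]-5-methyl-2H-pyran-2-one | C=CCCC(=C)[C@H]1CC(C)(C)[C@@H]1CCC1=C(C[C@H]2C(=C)CC[C@@H]3[C@]2(C)CCC[C@]3(C)C(=O)O)C(C)=COC1=O | intermediate
15 | bridged lactone: C12′(=O)–O–C14 bridge over ring A, alkene C12=C13, rings A/B trans-fused at C4′–C5′, other centres as in the target | C=C1CC[C@H]2C[C@H]3OC(=O)[C@]2(CC[C@@H]2[C@@H]1CC2(C)C)C(C[C@H]2C(=C)CC[C@@H]4[C@]2(C)CCC[C@]4(C)C(=O)O)=C3C | intermediate
16 | CNP0330729.1 | C=C1CC[C@H]2CC=C(C)[C@@H](C[C@H]3C(=C)CC[C@@H]4[C@]3(C)CCC[C@]4(C)C(=O)O)[C@]2(C(=O)O)CC[C@@H]2[C@@H]1CC2(C)C | target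

Total step count: 11. Longest linear sequence: 10 steps (steps 1–4 and 6–11).

Steps most likely to fail

1. Step 10. The cycloaddition may take place at the 1,1-disubstituted C8′=C13′ alkene through the shorter four-atom tether instead of closing ring B, or fail to discriminate between the alkenes. The fallback sets out from 14 and comes back at 15. mCPBA (2.1 equiv, NaHCO3, CH2Cl2, 0 °C) epoxidises the two 1,1-disubstituted alkenes faster than the monosubstituted C5′=C15 to give the bis-epoxide F1 as a mixture of epoxide diastereomers. The pressure cycloaddition is then run on F1, in which only the wanted dienophile is left, to give the bridged lactone bis-epoxide F2. Oxygen-atom transfer to PPh3 catalysed by MeReO3 restores both methylidene groups and returns to 15.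

2. Step 11. Ionisation of the hindered allylic C14–O bond may be slow, or hydride may be delivered to C14 and leave the tetrasubstituted C12=C13 alkene. The fallback sets out from 15 and comes back at 16. Sodium allyloxide in allyl alcohol opens the lactone to the cis-14-hydroxy allyl ester F3. Myers reductive transposition (2-nitrobenzenesulfonyl hydrazide, PPh3, DEAD, −30 → 23 °C) displaces the C14 oxygen with inversion; the allylic diazene loses N2 with suprafacial transfer of H to C12, anti to the carboxyl as required, giving the 12′-allyl ester F4. Pd(PPh3)4 and morpholine then remove the allyl group to give 16.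

3. Step 9. Oxidative addition and transmetalation at the tetrasubstituted enol triflate may be slow, and the triflate may hydrolyse back to 11 under the aqueous base. The fallback sets out from 9 (with 7) and comes back at 14. The alkenylzinc reagent from 1-ethoxyprop-1-yne (Cp2Zr(H)Cl, then Me2Zn) adds to aldehyde 9, pre-neutralised as in step 6, to give the allylic alcohol F5, and MnO2 oxidises it to the β-ethoxy enone F6. The lithium enolate of 7 adds 1,2 to F6 to give the tertiary alcohol F7 (not isolated). Aqueous acid (TsOH, acetone/H2O) then dehydrates, hydrolyses the enol ether and lactonises to pyrone 14, the C4′=C12 geometry equilibrating through the γ-ester enal tautomer.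

Further compounds
F1 | step 10 | bis-epoxide of pyrone 14 (8′,13′- and 8,17-epoxides, epoxide diastereomers) | C=CCCC1(CO1)[C@H]1CC(C)(C)[C@@H]1CCC1=C(C[C@H]2C3(CO3)CC[C@@H]3[C@]2(C)CCC[C@]3(C)C(=O)O)C(C)=COC1=O
F2 | step 10 | bis-epoxide of bridged lactone 15 | C1OC15CC[C@H]2C[C@H]3OC(=O)[C@]2(CC[C@@H]2[C@@H]5CC2(C)C)C(C[C@H]2C6(CO6)CC[C@@H]4[C@]2(C)CCC[C@]4(C)C(=O)O)=C3C
F3 | step 11 | 12′-allyl ester of the ring-opened 14-hydroxy acid (C14–OH cis to the C12′ ester, alkene C12=C13) | C=C1CC[C@H]2C[C@@H](O)C(C)=C(C[C@H]3C(=C)CC[C@@H]4[C@]3(C)CCC[C@]4(C)C(=O)O)[C@]2(C(=O)OCC=C)CC[C@@H]2[C@@H]1CC2(C)C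
F4 | step 11 | 12′-allyl ester of 16 | C=C1CC[C@H]2CC=C(C)[C@@H](C[C@H]3C(=C)CC[C@@H]4[C@]3(C)CCC[C@]4(C)C(=O)O)[C@]2(C(=O)OCC=C)CC[C@@H]2[C@@H]1CC2(C)C
F5 | step 9 | (E)-4-ethoxy-3-methyl-1-(fragment B)but-3-en-2-ol (mixture at the carbinol carbon) | CCO/C=C(\C)C(O)C[C@H]1C(=C)CC[C@@H]2[C@]1(C)CCC[C@]2(C)C(=O)O
F6 | step 9 | (E)-4-ethoxy-3-methyl-1-(fragment B)but-3-en-2-one | CCO/C=C(\C)C(=O)C[C@H]1C(=C)CC[C@@H]2[C@]1(C)CCC[C@]2(C)C(=O)O
F7 | step 9 | methyl (4E)-5-ethoxy-2-[2-(fragment A)ethyl]-3-[(fragment B)methyl]-3-hydroxy-4-methylpent-4-enoate (mixture at C4′ and C12) | C=CCCC(=C)[C@H]1CC(C)(C)[C@@H]1CCC(C(=O)OC)C(O)(C[C@H]1C(=C)CC[C@@H]2[C@]1(C)CCC[C@]2(C)C(=O)O)/C(C)=C/OCC
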